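**Plan**

- Retrosynthesis first cuts the C11–O aryl ether (Mitsunobu with umbelliferone). It then traces the C4–C5 bond of ring A back to a C3–C5 bond, so ring A (C1–C5, C10) comes from the cyclopentanol ring C1–C2–C3–C5–C10 of a trans-hydrindane carrying a 2-methyloxiranyl group on C3.
- The enabling feature is the secondary C3 carbinol next to the quaternary C4 with its CH2O arm. This 1,3-dioxygen pattern is the reduced form of a β-hydroxy ketone, the product of a semipinacol shift; the acetate and H3 then come from acetaldehyde by Tishchenko hydride transfer.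
- Further cuts: C2–C3 (alkene hydroacylation), C8=CH2, C9–C11 and C10–vinyl (Mannich/oxa-Michael and cuprate addition on a 3-methylcyclohexenone), C10–CH3, and ring B itself (Michael/aldol of aldehyde 1 with methyl vinyl ketone).
- Forward order: ring B, then the five-membered ring, then ring A by one-carbon expansion, then the coumarin ether.
- Stereochemistry: C5 from the prolinol ether catalyst; C10 by cuprate addition anti to the C5 substituent; C9 by protonation/equilibration; C4 by hydroxyl-directed epoxidation and invertive 1,2-shift; C3 by intramolecular hydride delivery.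

Key step: step 12

Remark: atom labels follow the target (ring A = C1–C5, C10; ring B = C5–C10; C11 = CH2O carbon on C9) and are kept for every intermediate.

Step 1
Reactants: 1 3-[(tert-butyldiphenylsilyl)oxy]propanal; 2 but-3-en-2-one (methyl vinyl ketone)
Product: 3 (R)-2-{[(tert-butyldiphenylsilyl)oxy]methyl}-5-oxohexanal
Conditions: (R)-2-[methoxy(diphenyl)methyl]pyrrolidine (5 mol%), ethyl 3,4-dihydroxybenzoate (20 mol%), neat, 4 °C
Reagents that add atoms: none
Why: Enamine-catalysed asymmetric Michael addition: the (R)-diarylprolinol ether forms the E-enamine of 1 and its diphenyl(methoxy)methyl group blocks one face, so methyl vinyl ketone should add to the other face and set the future C5 as R.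

Step 2
Reactants: 3 (R)-2-{[(tert-butyldiphenylsilyl)oxy]methyl}-5-oxohexanal
Product: 4 (S)-4-{[(tert-butyldiphenylsilyl)oxy]methyl}cyclohex-2-en-1-one
Conditions: TsOH·H2O (10 mol%), toluene, 50 °C
Reagents that add atoms: none
Why: Acid-catalysed intramolecular aldol condensation (Robinson-type closure of ring B, methyl ketone enol onto the aldehyde, then dehydration) leaves the C5 stereocentre untouched, and acid is chosen over base to avoid β-elimination of the silyloxy group.

Step 3
Reactants: 4 (S)-4-{[(tert-butyldiphenylsilyl)oxy]methyl}cyclohex-2-en-1-one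
Product: 6 (S)-4-{[(tert-butyldiphenylsilyl)oxy]methyl}-3-methylcyclohex-2-en-1-one, via trimethylsilyl enol ether 5 (not isolated)
Conditions: MeMgBr, CuBr·SMe2 (10 mol%), TMSCl, THF, −78 °C; then Pd(OAc)2 (1.1 equiv), MeCN, 25 °C
Reagents that add atoms: methylmagnesium bromide, C[Mg]Br
Why: Copper-catalysed conjugate addition of the methyl Grignard reagent (trapped by TMSCl, methyl trans to the C5 substituent) followed by Saegusa–Ito dehydrosilylation with divalent palladium returns the enone with the methyl now on C10, so the transient stereocentre is erased and C5 is untouched.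

Step 4
Reactants: 6 (S)-4-{[(tert-butyldiphenylsilyl)oxy]methyl}-3-methylcyclohex-2-en-1-one
Product: 8 (3R,4S)-4-{[(tert-butyldiphenylsilyl)oxy]methyl}-2-[(dimethylamino)methyl]-3-ethenyl-3-methylcyclohexan-1-one (C2 epimers), via trimethylsilyl enol ether 7 (not isolated)
Conditions: CH2=CHMgBr, CuBr·SMe2 (20 mol%), TMSCl, THF, −78 → −30 °C; then CH2=NMe2+ I−, CH2Cl2, 25 °C; aq. NaHCO3
Reagents that add atoms: vinylmagnesium bromide, C=C[Mg]Br; N,N-dimethylmethyleneiminium iodide (Eschenmoser's salt), C=[N+](C)C.[I-]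
Why: Copper-catalysed conjugate addition of the vinyl Grignard reagent should occur anti to the C5 CH2OSi group (axial attack on the half-chair), creating quaternary C10 with vinyl trans to the C5 substituent, and the regiodefined silyl enol ether then undergoes a Mannich reaction at C9.

Step 5
Reactants: 8 (3R,4S)-4-{[(tert-butyldiphenylsilyl)oxy]methyl}-2-[(dimethylamino)methyl]-3-ethenyl-3-methylcyclohexan-1-one
Product: 11 (2R,3R,4S)-4-{[(tert-butyldiphenylsilyl)oxy]methyl}-3-ethenyl-2-{[(4-methoxyphenyl)methoxy]methyl}-3-methylcyclohexan-1-one, via methiodide 9 (not isolated), via exo-methylene ketone 10 (not isolated)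
Conditions: MeI, Et2O, 25 °C; then 4-MeOC6H4CH2OH (6 equiv), NaH (1.5 equiv), THF, 0 → 25 °C
Reagents that add atoms: 4-methoxybenzyl alcohol, COc1ccc(CO)cc1
Why: Exhaustive methylation and E1cB (Hofmann-type) elimination give the exo-methylene ketone, to which the 4-methoxybenzyl alkoxide adds reversibly (oxa-Michael); C9 is set by protonation of the enolate anti to the axial C10 methyl, which is also the thermodynamic epimer with CH2OPMB equatorial and cis to that methyl.

Step 6
Reactants: 11 (2R,3R,4S)-4-{[(tert-butyldiphenylsilyl)oxy]methyl}-3-ethenyl-2-{[(4-methoxyphenyl)methoxy]methyl}-3-methylcyclohexan-1-one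
Product: 12 tert-butyl{[(1S,2R,3R)-2-ethenyl-3-{[(4-methoxyphenyl)methoxy]methyl}-2-methyl-4-methylidenecyclohexyl]methoxy}diphenylsilane
Conditions: Zn, CH2Br2, TiCl4 (pre-formed reagent), THF/CH2Cl2, 0 → 25 °C
Reagents that add atoms: dibromomethane, BrCBr
Why: Lombardo methylenation with the zinc–titanium gem-dimetallic reagent is non-basic, so the epimerisable C9 centre and the β-alkoxy group survive while the hindered ketone becomes the C8 exocyclic alkene.

Step 7
Reactants: 12 tert-butyl{[(1S,2R,3R)-2-ethenyl-3-{[(4-methoxyphenyl)methoxy]methyl}-2-methyl-4-methylidenecyclohexyl]methoxy}diphenylsilane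
Product: 13 [(1S,2R,3R)-2-ethenyl-3-{[(4-methoxyphenyl)methoxy]methyl}-2-methyl-4-methylidenecyclohexyl]methanol
Conditions: Bu4NF, THF, 25 °C
Reagents that add atoms: none
Why: Fluoride-induced desilylation frees the primary alcohol on C5 selectively, since the PMB ether and the alkenes are inert to fluoride.

Step 8
Reactants: 13 [(1S,2R,3R)-2-ethenyl-3-{[(4-methoxyphenyl)methoxy]methyl}-2-methyl-4-methylidenecyclohexyl]methanol
Product: 14 (1S,2S,3R)-2-ethenyl-3-{[(4-methoxyphenyl)methoxy]methyl}-2-methyl-4-methylidenecyclohexane-1-carbaldehyde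
Conditions: Dess–Martin periodinane, NaHCO3, CH2Cl2, 0 → 25 °C
Reagents that add atoms: none
Why: Buffered Dess–Martin oxidation should give the aldehyde without epimerising C5, whose formyl group is equatorial and trans to the vinyl group.

Step 9
Reactants: 14 (1S,2S,3R)-2-ethenyl-3-{[(4-methoxyphenyl)methoxy]methyl}-2-methyl-4-methylidenecyclohexane-1-carbaldehyde
Product: 15 (3aS,4R,7aS)-4-{[(4-methoxyphenyl)methoxy]methyl}-3a-methyl-5-methylideneoctahydro-1H-inden-1-one (trans ring fusion)
Conditions: [Rh(nbd)(dppe)]BF4 (5 mol%, activated with H2), CH2Cl2, 25 °C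
Reagents that add atoms: none
Why: Rhodium-catalysed intramolecular alkene hydroacylation of the 4-pentenal unit (C3 formyl, C1=C2 vinyl) forms the C2–C3 bond and the cyclopentanone through aldehyde C–H oxidative addition, hydride insertion and reductive elimination; the trans-diequatorial formyl and vinyl groups become the trans ring fusion under neutral conditions that should not epimerise C5.

Step 10
Reactants: 15 (3aS,4R,7aS)-4-{[(4-methoxyphenyl)methoxy]methyl}-3a-methyl-5-methylideneoctahydro-1H-inden-1-one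
Product: 16 (1R,3aS,4R,7aS)-4-{[(4-methoxyphenyl)methoxy]methyl}-3a-methyl-5-methylidene-1-(prop-1-en-2-yl)octahydro-1H-inden-1-ol
Conditions: CH2=C(CH3)MgBr, CeCl3, THF, −78 °C
Reagents that add atoms: isopropenylmagnesium bromide, CC(=C)[Mg]Br
Why: Organocerium 1,2-addition is non-basic and suppresses enolisation of the epimerisable trans-hydrindanone; attack from the H5 face, anti to the 1,3-related angular C10 methyl, should place the C3 hydroxyl cis to that methyl, a centre that is erased later.

Step 11
Reactants: 16 (1R,3aS,4R,7aS)-4-{[(4-methoxyphenyl)methoxy]methyl}-3a-methyl-5-methylidene-1-(prop-1-en-2-yl)octahydro-1H-inden-1-ol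
Product: 17 (1R,3aS,4R,7aS)-4-{[(4-methoxyphenyl)methoxy]methyl}-3a-methyl-5-methylidene-1-[(2S)-2-methyloxiran-2-yl]octahydro-1H-inden-1-ol
Conditions: VO(acac)2 (5 mol%), t-BuOOH, CH2Cl2, 0 → 25 °C
Reagents that add atoms: tert-butyl hydroperoxide, CC(C)(C)OO
Why: Hydroxyl-directed vanadium-catalysed epoxidation of the tertiary allylic alcohol leaves the remote C8 alkene alone, and oxygen transfer through the rotamer that keeps the C4 methyl beside the ring CH2 (C2) and not beside the ring-fusion carbon C5 (allylic 1,2-strain) should give the (S)-oxirane.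

Step 12
Reactants: 17 (1R,3aS,4R,7aS)-4-{[(4-methoxyphenyl)methoxy]methyl}-3a-methyl-5-methylidene-1-[(2S)-2-methyloxiran-2-yl]octahydro-1H-inden-1-ol
Product: 19 [(1R,2S,4aR,5R,8aS)-2-hydroxy-5-{[(4-methoxyphenyl)methoxy]methyl}-1,4a-dimethyl-6-methylidenedecahydronaphthalen-1-yl]methyl acetate, via hydroxy ketone 18 (not isolated)
Conditions: SmI2 (0.3 equiv), CH3CHO (8 equiv), THF, −10 → 25 °C
Reagents that add atoms: acetaldehyde, CC=O
Why: Trivalent samarium formed in situ from SmI2 and the aldehyde binds the C3 alkoxide and the oxirane oxygen, the C4–O bond ionises and the ring bond C3–C5 shifts to C4 anti to the departing oxygen while C3 becomes a ketone (semipinacol rearrangement of a 2,3-epoxy alcohol), turning the cyclopentanol ring C1–C2–C3–C5–C10 into ring A of hydroxy ketone 18. Acetaldehyde then forms a samarium hemiacetal on the new C4 hydroxymethyl group and a hydride passes from the hemiacetal carbon to the C3 carbonyl through a six-membered chair transition state (Evans–Tishchenko reduction), releasing the primary acetate and the free C3 hydroxyl; the closest known reaction type is the SmI2-promoted tandem semipinacol rearrangement/Tishchenko reduction of α-hydroxy epoxides. Ring A is not closed by a cyclisation but arises by one-carbon ring expansion, a suprafacial 1,2-shift of ring carbon C5 with retention, so the trans ring fusion (H5 anti to the C10 methyl) is carried over. C4 is set by inversion at the oxirane carbon (C5 enters anti to the leaving oxygen, so the (S)-oxirane gives (R)-C4 with the oxymethyl arm axial and cis to the C10 methyl), and C3 is set by hydride delivery from the face of that axial arm, which places the hydroxyl axial and anti to CH2OAc (3S). The step needs migration of C5 and not C2, and survival of the C8 alkene and the PMB ether: C5 is the more substituted ring carbon, the usual winner in semipinacol shifts, and can lie anti-periplanar to the C4–O bond in the chelated rotamer, while the mild samarium Lewis acid should spare the 1,1-disubstituted alkene and the benzylic ether.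

Step 13
Reactants: 19 [(1R,2S,4aR,5R,8aS)-2-hydroxy-5-{[(4-methoxyphenyl)methoxy]methyl}-1,4a-dimethyl-6-methylidenedecahydronaphthalen-1-yl]methyl acetate
Product: 20 [(1R,2S,4aR,5R,8aS)-2-hydroxy-5-(hydroxymethyl)-1,4a-dimethyl-6-methylidenedecahydronaphthalen-1-yl]methyl acetate
Conditions: DDQ, CH2Cl2/pH 7 buffer, 0 °C
Reagents that add atoms: none
Why: Oxidative cleavage of the 4-methoxybenzyl ether by DDQ (benzylic hydride abstraction, then hydrolysis) frees the C11 hydroxyl, while the acetate, the secondary alcohol and the 1,1-disubstituted alkene should not react.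

Step 14
Reactants: 20 [(1R,2S,4aR,5R,8aS)-2-hydroxy-5-(hydroxymethyl)-1,4a-dimethyl-6-methylidenedecahydronaphthalen-1-yl]methyl acetate; 21 7-hydroxy-2H-chromen-2-one (umbelliferone)
Product: 22 [(1R,2S,4aR,5R,8aS)-2-hydroxy-1,4a-dimethyl-6-methylidene-5-{[(2-oxo-2H-chromen-7-yl)oxy]methyl}decahydronaphthalen-1-yl]methyl acetate (target)
Conditions: PPh3, DIAD, THF, 0 → 40 °C
Reagents that add atoms: none
Why: Mitsunobu etherification activates the primary C11 alcohol as its oxyphosphonium salt, which the acidic phenol of umbelliferone displaces, whereas the axial C3 hydroxyl next to quaternary C4 is too hindered to compete and no stereocentre is touched.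

**Compound list**

1 | 3-[(tert-butyldiphenylsilyl)oxy]propanal | O=CCCO[Si](c1ccccc1)(c1ccccc1)C(C)(C)C | starting material
2 | but-3-en-2-one (methyl vinyl ketone) | CC(=O)C=C | starting material
3 | (R)-2-{[(tert-butyldiphenylsilyl)oxy]methyl}-5-oxohexanal | CC(=O)CC[C@H](CO[Si](c1ccccc1)(c1ccccc1)C(C)(C)C)C=O | intermediate
4 | (S)-4-{[(tert-butyldiphenylsilyl)oxy]methyl}cyclohex-2-en-1-one | O=C1CC[C@H](CO[Si](c2ccccc2)(c2ccccc2)C(C)(C)C)C=C1 | intermediate
5 | tert-butyl{[(1S,2R)-2-methyl-4-[(trimethylsilyl)oxy]cyclohex-3-en-1-yl]methoxy}diphenylsilane (methyl trans to CH2OSi) | C[Si](C)(C)OC1=C[C@H](C)[C@@H](CO[Si](c2ccccc2)(c2ccccc2)C(C)(C)C)CC1 | intermediate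
6 | (S)-4-{[(tert-butyldiphenylsilyl)oxy]methyl}-3-methylcyclohex-2-en-1-one | O=C1CC[C@H](CO[Si](c2ccccc2)(c2ccccc2)C(C)(C)C)C(C)=C1 | intermediate
7 | tert-butyl{[(1S,2R)-2-ethenyl-2-methyl-4-[(trimethylsilyl)oxy]cyclohex-3-en-1-yl]methoxy}diphenylsilane (vinyl trans to CH2OSi) | C[Si](C)(C)OC1=C[C@](C)(C=C)[C@@H](CO[Si](c2ccccc2)(c2ccccc2)C(C)(C)C)CC1 | intermediate
8 | (3R,4S)-4-{[(tert-butyldiphenylsilyl)oxy]methyl}-2-[(dimethylamino)methyl]-3-ethenyl-3-methylcyclohexan-1-one (C2 epimers; centre erased in step 5) | O=C1CC[C@H](CO[Si](c2ccccc2)(c2ccccc2)C(C)(C)C)[C@@](C)(C=C)C1CN(C)C | intermediate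
9 | methiodide of 8: {[(2R,3S)-3-{[(tert-butyldiphenylsilyl)oxy]methyl}-2-ethenyl-2-methyl-6-oxocyclohexyl]methyl}trimethylammonium iodide | O=C1CC[C@H](CO[Si](c2ccccc2)(c2ccccc2)C(C)(C)C)[C@@](C)(C=C)C1C[N+](C)(C)C.[I-] | intermediate
10 | (3R,4S)-4-{[(tert-butyldiphenylsilyl)oxy]methyl}-3-ethenyl-3-methyl-2-methylidenecyclohexan-1-one | O=C1CC[C@H](CO[Si](c2ccccc2)(c2ccccc2)C(C)(C)C)[C@@](C)(C=C)C1=C | intermediate
11 | (2R,3R,4S)-4-{[(tert-butyldiphenylsilyl)oxy]methyl}-3-ethenyl-2-{[(4-methoxyphenyl)methoxy]methyl}-3-methylcyclohexan-1-one | O=C1CC[C@H](CO[Si](c2ccccc2)(c2ccccc2)C(C)(C)C)[C@@](C)(C=C)[C@@H]1COCc1ccc(OC)cc1 | intermediate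
12 | tert-butyl{[(1S,2R,3R)-2-ethenyl-3-{[(4-methoxyphenyl)methoxy]methyl}-2-methyl-4-methylidenecyclohexyl]methoxy}diphenylsilane | C=C1CC[C@H](CO[Si](c2ccccc2)(c2ccccc2)C(C)(C)C)[C@@](C)(C=C)[C@@H]1COCc1ccc(OC)cc1 | intermediate
13 | [(1S,2R,3R)-2-ethenyl-3-{[(4-methoxyphenyl)methoxy]methyl}-2-methyl-4-methylidenecyclohexyl]methanol | C=C1CC[C@H](CO)[C@@](C)(C=C)[C@@H]1COCc1ccc(OC)cc1 | intermediate
14 | (1S,2S,3R)-2-ethenyl-3-{[(4-methoxyphenyl)methoxy]methyl}-2-methyl-4-methylidenecyclohexane-1-carbaldehyde | C=C1CC[C@H](C=O)[C@@](C)(C=C)[C@@H]1COCc1ccc(OC)cc1 | intermediate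
15 | (3aS,4R,7aS)-4-{[(4-methoxyphenyl)methoxy]methyl}-3a-methyl-5-methylideneoctahydro-1H-inden-1-one (trans-fused) | C=C1CC[C@@H]2C(=O)CC[C@@]2(C)[C@@H]1COCc1ccc(OC)cc1 | intermediate
16 | (1R,3aS,4R,7aS)-4-{[(4-methoxyphenyl)methoxy]methyl}-3a-methyl-5-methylidene-1-(prop-1-en-2-yl)octahydro-1H-inden-1-ol (OH cis to angular methyl) | C=C1CC[C@@H]2[C@@](O)(C(C)=C)CC[C@@]2(C)[C@@H]1COCc1ccc(OC)cc1 | intermediate
17 | (1R,3aS,4R,7aS)-4-{[(4-methoxyphenyl)methoxy]methyl}-3a-methyl-5-methylidene-1-[(2S)-2-methyloxiran-2-yl]octahydro-1H-inden-1-ol | C=C1CC[C@@H]2[C@@](O)([C@]3(C)CO3)CC[C@@]2(C)[C@@H]1COCc1ccc(OC)cc1 | intermediate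
18 | (1R,4aR,5R,8aS)-1-(hydroxymethyl)-5-{[(4-methoxyphenyl)methoxy]methyl}-1,4a-dimethyl-6-methylideneoctahydronaphthalen-2(1H)-one | C=C1CC[C@@H]2[C@](C)(CO)C(=O)CC[C@@]2(C)[C@@H]1COCc1ccc(OC)cc1 | intermediate
19 | [(1R,2S,4aR,5R,8aS)-2-hydroxy-5-{[(4-methoxyphenyl)methoxy]methyl}-1,4a-dimethyl-6-methylidenedecahydronaphthalen-1-yl]methyl acetate | C=C1CC[C@@H]2[C@](C)(COC(C)=O)[C@@H](O)CC[C@@]2(C)[C@@H]1COCc1ccc(OC)cc1 | intermediate
20 | [(1R,2S,4aR,5R,8aS)-2-hydroxy-5-(hydroxymethyl)-1,4a-dimethyl-6-methylidenedecahydronaphthalen-1-yl]methyl acetate | C=C1CC[C@@H]2[C@](C)(COC(C)=O)[C@@H](O)CC[C@@]2(C)[C@@H]1CO | intermediate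
21 | 7-hydroxy-2H-chromen-2-one (umbelliferone) | O=c1ccc2ccc(O)cc2o1 | starting material
22 | [(1R,2S,4aR,5R,8aS)-2-hydroxy-1,4a-dimethyl-6-methylidene-5-{[(2-oxo-2H-chromen-7-yl)oxy]methyl}decahydronaphthalen-1-yl]methyl acetate | C=C1CC[C@@H]2[C@](C)(COC(C)=O)[C@@H](O)CC[C@@]2(C)[C@@H]1COc1ccc2ccc(=O)oc2c1 | target

**Step count and risks**

Total step count: 14. Longest linear sequence: 14 steps (1 → 22).

Steps most likely to fail:

1. Step 11, directed epoxidation. The facial selectivity at the isopropenyl group may be low or reversed, because the two ring carbons on C3 (C2 and C5) differ only moderately in size; the wrong oxirane would give the C4 epimer after the shift. The fallback sets out from 15 and returns at 17. Ketone 15 would be treated with 1-ethoxyvinyllithium and CeCl3 (THF, −78 °C) to give the enol ether carbinol F1. Mild hydrolysis (aqueous oxalic acid, THF) would give the tertiary α-hydroxy methyl ketone F2. Methylene transfer from dimethylsulfonium methylide (Me3S+ I−, KOt-Bu, DMSO/THF, low temperature; Corey–Chaykovsky epoxidation) to the C4 carbonyl would then give 17. Here C4 is set by acyclic 1,2-induction in a carbonyl addition (ylide anti to the carbinol oxygen, passing the smaller ring CH2), an element independent of the hydroxyl-directed oxygen transfer.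

2. Step 12, tandem ring expansion/reduction. The samarium species may be too weak to ionise the oxirane, the hydride transfer from the neopentyl hemiacetal may be slow, or the acetyl group may migrate to O3. The fallback sets out from 17 and returns at 19, with the three events uncoupled. ZnBr2 in CH2Cl2 at 0 °C would effect only the semipinacol shift, and hydroxy ketone 18 would be isolated. Hydroxyl-directed reduction with Me4NBH(OAc)3 (MeCN/AcOH, −20 °C; Evans–Saksena reduction) would deliver hydride from the CH2OH face to give the anti diol F3. Selective acetylation of the primary hydroxyl (AcCl, 2,4,6-collidine, CH2Cl2, −78 °C) would give 19.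

3. Step 9, hydroacylation. The acyl rhodium hydride may decarbonylate, rhodium hydride may isomerise the exocyclic alkene, or C5 may epimerise. The fallback sets out from 14 and returns at 15, closing the five-membered ring by olefin metathesis instead. Vinylmagnesium bromide (THF, −78 °C) would give the divinyl carbinol F4 as a mixture of C3 epimers. Ring-closing metathesis with the second-generation Grubbs catalyst RuCl2(=CHPh)(PCy3)(H2IMes) (CH2Cl2, 40 °C) would give the trans-fused cyclopentenol F5. Dess–Martin oxidation would give the cyclopentenone F6. Conjugate reduction with Stryker's reagent [(Ph3P)CuH]6 (toluene, 25 °C) would give 15 without touching the 1,1-disubstituted alkene.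

**Further compounds**

F1 | step 11 | (1R,3aS,4R,7aS)-1-(1-ethoxyethenyl)-4-{[(4-methoxyphenyl)methoxy]methyl}-3a-methyl-5-methylideneoctahydro-1H-inden-1-ol | C=C1CC[C@@H]2[C@@](O)(C(=C)OCC)CC[C@@]2(C)[C@@H]1COCc1ccc(OC)cc1
F2 | step 11 | 1-[(1R,3aS,4R,7aS)-1-hydroxy-4-{[(4-methoxyphenyl)methoxy]methyl}-3a-methyl-5-methylideneoctahydro-1H-inden-1-yl]ethan-1-one | C=C1CC[C@@H]2[C@@](O)(C(C)=O)CC[C@@]2(C)[C@@H]1COCc1ccc(OC)cc1
F3 | step 12 | (1R,2S,4aR,5R,8aS)-1-(hydroxymethyl)-5-{[(4-methoxyphenyl)methoxy]methyl}-1,4a-dimethyl-6-methylidenedecahydronaphthalen-2-ol | C=C1CC[C@@H]2[C@](C)(CO)[C@@H](O)CC[C@@]2(C)[C@@H]1COCc1ccc(OC)cc1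
F4 | step 9 | 1-[(1S,2S,3R)-2-ethenyl-3-{[(4-methoxyphenyl)methoxy]methyl}-2-methyl-4-methylidenecyclohexyl]prop-2-en-1-ol (carbinol epimers) | C=C1CC[C@H](C(O)C=C)[C@@](C)(C=C)[C@@H]1COCc1ccc(OC)cc1
F5 | step 9 | (3aS,4R,7aS)-4-{[(4-methoxyphenyl)methoxy]methyl}-3a-methyl-5-methylidene-3a,4,5,6,7,7a-hexahydro-1H-inden-1-ol (carbinol epimers, trans-fused) | C=C1CC[C@@H]2C(O)C=C[C@@]2(C)[C@@H]1COCc1ccc(OC)cc1
F6 | step 9 | (3aS,4R,7aS)-4-{[(4-methoxyphenyl)methoxy]methyl}-3a-methyl-5-methylidene-3a,4,5,6,7,7a-hexahydro-1H-inden-1-one | C=C1CC[C@@H]2C(=O)C=C[C@@]2(C)[C@@H]1COCc1ccc(OC)cc1
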